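**Retrosynthetic overview**

1. The target is an apigenin in which ring A (C4a, C5–OH, C6–aryl, C7–OH, C8–H, C8a) carries ring D, the 2-methoxy-5-(methoxycarbonyl)phenyl group, at C6 between the two phenol oxygens and shares its C4a–C8a edge with pyranone ring C. The plan builds this fully substituted ring A last, onto an intact ring C.
2. After removal of the O7 silyl and O4' benzyl groups, ring A is cut at C8–C8a, C5–C6, C7–C8 and C4a–C5 into 2-diazoacetyl-4-pyranone 9 (rings B and C, plus C5 and C8) and aryl siloxyalkyne 16 (ring D, plus C6 and C7).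
3. Compound 9 comes from 4'-(benzyloxy)acetophenone by two Claisen chain extensions (ethyl acetate, then diethyl oxalate), cyclodehydration to the pyranone-2-carboxylate, hydrolysis, acid chloride formation and acylation of diazomethane.
4. Compound 16 comes from methyl 3-iodo-4-methoxybenzoate by Sonogashira ethynylation, desilylation, acetylide oxidation and O-silylation.
5. Ring order: rings B and D are bought, ring C closes in step 3, ring A closes in step 10; steps 11 and 12 only unmask O7 and O4'.

Key step: step 10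

Remark: the target has no stereocentre, and the C6–aryl axis (flanked by OH, OH and OMe/H) is taken as freely rotating, so no stereocontrol is planned.

**Route**

Step 1
Reactants: 1 4'-(benzyloxy)acetophenone; 2 ethyl acetate
Product: 3 1-[4-(benzyloxy)phenyl]butane-1,3-dione
Conditions: NaH (2.5 equiv), 2 (3 equiv), THF, 0 °C → reflux; then 1 M HCl
Reagents that add atoms: none
Why: Crossed Claisen condensation in which the sodium enolate of the aryl methyl ketone is acylated by ethyl acetate and the equilibrium is pulled through by deprotonation of the 1,3-diketone, the benzyl ether being inert to NaH.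

Step 2
Reactants: 3 1-[4-(benzyloxy)phenyl]butane-1,3-dione; 4 diethyl oxalate
Product: 5 ethyl 6-[4-(benzyloxy)phenyl]-2,4,6-trioxohexanoate
Conditions: LiN(i-Pr)2 (3.2 equiv), THF, −78 → 0 °C; cannulated into 4 (1.5 equiv), THF, −78 °C → rt; then 1 M HCl
Reagents that add atoms: none
Why: Claisen acylation of the 1,3-diketone dianion (Harris-type terminal acylation), in which the non-stabilised methyl carbanion is the more nucleophilic site and the extra base covers the more acidic triketone product.

Step 3
Reactants: 5 ethyl 6-[4-(benzyloxy)phenyl]-2,4,6-trioxohexanoate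
Product: 6 ethyl 6-[4-(benzyloxy)phenyl]-4-oxo-4H-pyran-2-carboxylate
Conditions: conc. HCl (cat.), EtOH, reflux
Reagents that add atoms: none
Why: Acid-catalysed cyclodehydration of the 1,3,5-tricarbonyl array (enol oxygen at C6 onto the C2 keto group, then loss of water) closes 4-pyranone ring C, with ethanol keeping the ethyl ester unchanged and the dilute acid sparing the benzyl ether.

Step 4
Reactants: 6 ethyl 6-[4-(benzyloxy)phenyl]-4-oxo-4H-pyran-2-carboxylate
Product: 7 6-[4-(benzyloxy)phenyl]-4-oxo-4H-pyran-2-carboxylic acid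
Conditions: LiOH·H2O (1.2 equiv), THF/H2O, 0 °C; then 1 M HCl
Reagents that add atoms: lithium hydroxide, [Li+].[OH-]
Why: Saponification of an ester activated by the electron-poor pyranone should outrun hydroxide addition to the ring at 0 °C, and any ring-opened triketone recloses on the acidic work-up.

Step 5
Reactants: 7 6-[4-(benzyloxy)phenyl]-4-oxo-4H-pyran-2-carboxylic acid
Product: 8 6-[4-(benzyloxy)phenyl]-4-oxo-4H-pyran-2-carbonyl chloride
Conditions: (COCl)2 (1.5 equiv), DMF (cat.), CH2Cl2, 0 °C → rt; evaporate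
Reagents that add atoms: oxalyl chloride, O=C(Cl)C(=O)Cl
Why: Vilsmeier-type conversion of a carboxylic acid into its chloride under conditions that leave the pyranone and the benzyl ether alone, the crude chloride being used directly after evaporation.

Step 6
Reactants: 8 6-[4-(benzyloxy)phenyl]-4-oxo-4H-pyran-2-carbonyl chloride
Product: 9 2-(diazoacetyl)-6-[4-(benzyloxy)phenyl]-4H-pyran-4-one
Conditions: CH2N2 (3 equiv, ethereal, from N-methyl-N-nitroso-p-toluenesulfonamide), THF/Et2O, 0 °C
Reagents that add atoms: diazomethane, C=[N+]=[N-]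
Why: Arndt–Eistert-type acylation of diazomethane by the acid chloride, with the excess diazomethane consuming the HCl so that no chloromethyl ketone forms.

Step 7
Reactants: 10 methyl 3-iodo-4-methoxybenzoate; 11 trimethylsilylacetylene
Product: 12 methyl 4-methoxy-3-[(trimethylsilyl)ethynyl]benzoate
Conditions: PdCl2(PPh3)2 (2 mol %), CuI (4 mol %), Et3N, THF, rt
Reagents that add atoms: none
Why: Sonogashira coupling of an aryl iodide, which tolerates the methyl ester and the ortho methoxy group.

Step 8
Reactants: 12 methyl 4-methoxy-3-[(trimethylsilyl)ethynyl]benzoate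
Product: 13 methyl 3-ethynyl-4-methoxybenzoate
Conditions: K2CO3 (0.2 equiv), MeOH, rt
Reagents that add atoms: none
Why: Base-catalysed methanolysis of the alkynyl C–Si bond, in a solvent where any transesterification of the methyl ester is degenerate.

Step 9
Reactants: 13 methyl 3-ethynyl-4-methoxybenzoate
Product: 16 methyl 4-methoxy-3-[(triisopropylsilyloxy)ethynyl]benzoate, via lithium acetylide 14 (not isolated), via lithium ynolate 15 (not isolated)
Conditions: LiN(SiMe3)2 (2.2 equiv), THF, −78 °C; t-BuOOH (1.0 equiv, in decane), −78 → 0 °C; i-Pr3SiOTf (1.2 equiv), −78 °C; hexane/aq. NaHCO3 work-up, Et3N-deactivated silica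
Reagents that add atoms: tert-butyl hydroperoxide, CC(C)(C)OO; triisopropylsilyl trifluoromethanesulfonate, CC(C)[Si](OS(=O)(=O)C(F)(F)F)(C(C)C)C(C)C
Why: Oxidation of the lithium acetylide by lithium tert-butyl peroxide (electrophilic oxygen transfer with loss of LiOt-Bu) gives the ynolate, which the hard, bulky silyl triflate traps on oxygen, while the non-nucleophilic amide base and the low electrophilicity of the para-methoxy benzoate should keep the ester intact below 0 °C.

Step 10
Reactants: 9 2-(diazoacetyl)-6-[4-(benzyloxy)phenyl]-4H-pyran-4-one; 16 methyl 4-methoxy-3-[(triisopropylsilyloxy)ethynyl]benzoate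
Product: 21 methyl 3-{2-[4-(benzyloxy)phenyl]-5-hydroxy-4-oxo-7-[(triisopropylsilyl)oxy]-4H-chromen-6-yl}-4-methoxybenzoate, via pyranylketene 17 (not isolated), via cyclobutenone 18 (not isolated), via dienylketene 19 (not isolated), via cyclohexadienone tautomer 20 (not isolated)
Conditions: 9 (1.0 equiv), 16 (1.3 equiv), degassed ClCH2CH2Cl, hν (440 nm LEDs), rt; then 80 °C
Reagents that add atoms: none
Why: Proposed new method: excitation of the diazo n–π* band of 9 expels N2 with a Wolff 1,2-shift of pyranone C2 from the acyl carbon to the diazo carbon (C8–C8a), giving ketene 17, which adds the siloxyalkyne [2+2] across its C=C bond (C5–C6 and C7–C8) to cyclobutenone 18; on heating, 18 opens reversibly by conrotatory four-electron electrocyclic cleavage of the C5–C8 bond to dienylketene 19. Ring A then closes by thermal disrotatory six-electron electrocyclization of 19, the ketene carbon bonding to pyranone C3 (C4a–C5), and the doubly activated C4a–H of 20 enolises to the C5 phenol chelated to the C4 carbonyl. The closest known reaction type is the Danheiser benzannulation of photochemically generated aryl- and heteroarylketenes with siloxyalkynes; what is new is a 4-pyranone as the ketene carrier, whose C2=C3 enol ether bond is polarised correctly (nucleophilic C3 toward the electrophilic ketene carbon) and should give up less aromatic stabilisation than the benzene or thiophene rings known to take part. No stereocentre is formed, and the geometry of the ring opening needs no control because dienylketene isomers that cannot cyclise revert to 18. The step needs one regiochemical outcome in the [2+2] event, and the polarisation of the ynol ether secures it: the nucleophilic aryl-bearing carbon attacks the ketene carbonyl carbon, which places ring D at C6 beside the new C5–OH and the siloxy carbon at C7 beside C8–H, while the closure site is unambiguous because the only carbon neighbour of pyranone C2 is C3. Irradiation at 440 nm addresses only the diazoketone, so the 2-aryl-4-pyranone and the flavone product should stay out of the photochemistry.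

Step 11
Reactants: 21 methyl 3-{2-[4-(benzyloxy)phenyl]-5-hydroxy-4-oxo-7-[(triisopropylsilyl)oxy]-4H-chromen-6-yl}-4-methoxybenzoate
Product: 22 methyl 3-{2-[4-(benzyloxy)phenyl]-5,7-dihydroxy-4-oxo-4H-chromen-6-yl}-4-methoxybenzoate
Conditions: Bu4NF (1.1 equiv), AcOH (1.2 equiv), THF, 0 °C
Reagents that add atoms: none
Why: Fluoride-induced cleavage of the aryl silyl ether, driven by the Si–F bond and buffered with acetic acid so that the methyl ester and the benzyl ether are untouched.

Step 12
Reactants: 22 methyl 3-{2-[4-(benzyloxy)phenyl]-5,7-dihydroxy-4-oxo-4H-chromen-6-yl}-4-methoxybenzoate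
Product: 23 methyl 3-[5,7-dihydroxy-2-(4-hydroxyphenyl)-4-oxo-4H-chromen-6-yl]-4-methoxybenzoate
Conditions: H2 (1 atm), 10% Pd/C, THF/MeOH, rt
Reagents that add atoms: none
Why: Hydrogenolysis of the benzyl aryl ether over Pd/C at atmospheric pressure, conditions under which the flavone C2=C3 bond, the methyl ester and the aryl methyl ether should not be reduced.

**Compound list**

1 | 4'-(benzyloxy)acetophenone | CC(=O)c1ccc(OCc2ccccc2)cc1 | starting material
2 | ethyl acetate | CCOC(C)=O | starting material
3 | 1-[4-(benzyloxy)phenyl]butane-1,3-dione | CC(=O)CC(=O)c1ccc(OCc2ccccc2)cc1 | intermediate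
4 | diethyl oxalate | CCOC(=O)C(=O)OCC | starting material
5 | ethyl 6-[4-(benzyloxy)phenyl]-2,4,6-trioxohexanoate | CCOC(=O)C(=O)CC(=O)CC(=O)c1ccc(OCc2ccccc2)cc1 | intermediate
6 | ethyl 6-[4-(benzyloxy)phenyl]-4-oxo-4H-pyran-2-carboxylate | CCOC(=O)c1cc(=O)cc(-c2ccc(OCc3ccccc3)cc2)o1 | intermediate
7 | 6-[4-(benzyloxy)phenyl]-4-oxo-4H-pyran-2-carboxylic acid | OC(=O)c1cc(=O)cc(-c2ccc(OCc3ccccc3)cc2)o1 | intermediate
8 | 6-[4-(benzyloxy)phenyl]-4-oxo-4H-pyran-2-carbonyl chloride | ClC(=O)c1cc(=O)cc(-c2ccc(OCc3ccccc3)cc2)o1 | intermediate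
9 | 2-(diazoacetyl)-6-[4-(benzyloxy)phenyl]-4H-pyran-4-one | [N-]=[N+]=CC(=O)c1cc(=O)cc(-c2ccc(OCc3ccccc3)cc2)o1 | intermediate
10 | methyl 3-iodo-4-methoxybenzoate | COC(=O)c1ccc(OC)c(I)c1 | starting material
11 | trimethylsilylacetylene | C#C[Si](C)(C)C | starting material
12 | methyl 4-methoxy-3-[(trimethylsilyl)ethynyl]benzoate | COC(=O)c1ccc(OC)c(C#C[Si](C)(C)C)c1 | intermediate
13 | methyl 3-ethynyl-4-methoxybenzoate | COC(=O)c1ccc(OC)c(C#C)c1 | intermediate
14 | lithium acetylide of 13 (lithium [2-methoxy-5-(methoxycarbonyl)phenyl]ethynide) | COC(=O)c1ccc(OC)c(C#[C-])c1.[Li+] | intermediate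
15 | lithium ynolate (lithium 2-[2-methoxy-5-(methoxycarbonyl)phenyl]ethynolate) | COC(=O)c1ccc(OC)c(C#C[O-])c1.[Li+] | intermediate
16 | methyl 4-methoxy-3-[(triisopropylsilyloxy)ethynyl]benzoate | COC(=O)c1ccc(OC)c(C#CO[Si](C(C)C)(C(C)C)C(C)C)c1 | intermediate
17 | pyranylketene, 6-[4-(benzyloxy)phenyl]-2-(2-oxoethenyl)-4H-pyran-4-one | O=C=Cc1cc(=O)cc(-c2ccc(OCc3ccccc3)cc2)o1 | intermediate
18 | cyclobutenone, methyl 3-{3-[6-(4-benzyloxyphenyl)-4-oxo-4H-pyran-2-yl]-4-oxo-2-[(triisopropylsilyl)oxy]cyclobut-1-en-1-yl}-4-methoxybenzoate (racemic at the ring CH) | COC(=O)c1ccc(OC)c(C2=C(O[Si](C(C)C)(C(C)C)C(C)C)C(c3cc(=O)cc(-c4ccc(OCc5ccccc5)cc4)o3)C2=O)c1 | intermediate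
19 | dienylketene, methyl 3-{(3E)-4-[6-(4-benzyloxyphenyl)-4-oxo-4H-pyran-2-yl]-1-oxo-3-[(triisopropylsilyl)oxy]buta-1,3-dien-2-yl}-4-methoxybenzoate (pyranonyl group cis to the ketene-bearing carbon) | COC(=O)c1ccc(OC)c(C(=C=O)/C(O[Si](C(C)C)(C(C)C)C(C)C)=C\c2cc(=O)cc(-c3ccc(OCc4ccccc4)cc3)o2)c1 | intermediate
20 | cyclohexadienone tautomer, methyl 3-{2-[4-(benzyloxy)phenyl]-4,5-dioxo-7-[(triisopropylsilyl)oxy]-4a,5-dihydro-4H-chromen-6-yl}-4-methoxybenzoate (racemic at C4a) | COC(=O)c1ccc(OC)c(C2=C(O[Si](C(C)C)(C(C)C)C(C)C)C=C3OC(c4ccc(OCc5ccccc5)cc4)=CC(=O)C3C2=O)c1 | intermediate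
21 | methyl 3-{2-[4-(benzyloxy)phenyl]-5-hydroxy-4-oxo-7-[(triisopropylsilyl)oxy]-4H-chromen-6-yl}-4-methoxybenzoate | COC(=O)c1ccc(OC)c(-c2c(O[Si](C(C)C)(C(C)C)C(C)C)cc3oc(-c4ccc(OCc5ccccc5)cc4)cc(=O)c3c2O)c1 | intermediate
22 | methyl 3-{2-[4-(benzyloxy)phenyl]-5,7-dihydroxy-4-oxo-4H-chromen-6-yl}-4-methoxybenzoate | COC(=O)c1ccc(OC)c(-c2c(O)cc3oc(-c4ccc(OCc5ccccc5)cc4)cc(=O)c3c2O)c1 | intermediate
23 | methyl 3-[5,7-dihydroxy-2-(4-hydroxyphenyl)-4-oxo-4H-chromen-6-yl]-4-methoxybenzoate | COC(=O)c1ccc(OC)c(-c2c(O)cc3oc(-c4ccc(O)cc4)cc(=O)c3c2O)c1 | target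

**Count**

Total steps: 12. Longest linear sequence: 9 steps (steps 1–6, then 10–12); the ring D branch (steps 7–9) joins at step 10.

**Steps most likely to fail**

1. Step 10 (key step). The ketene may dimerise before it meets the alkyne, the pyranone chromophore may be drawn into rearrangement or dimerisation if it is excited after all, or the six-electron closure onto pyranone C3 may be so slow that the cyclobutenone decomposes on heating. The fallback uses known cross-coupling chemistry; it sets out from iodide 10 and comes back at target 23. Miyaura borylation of 10 (B2pin2, PdCl2(dppf), KOAc, dioxane, 80 °C) should give methyl 4-methoxy-3-(4,4,5,5-tetramethyl-1,3,2-dioxaborolan-2-yl)benzoate F1. Commercial apigenin (O=c1cc(-c2ccc(O)cc2)oc2cc(O)cc(O)c12) is benzylated at O7 and O4' (BnBr, K2CO3, DMF; the chelated 5-OH stays free) to 7,4'-di-O-benzylapigenin F2. Iodination ortho to the free 5-OH with BnMe3N+ ICl2−/CaCO3 in CH2Cl2/MeOH should give 7,4'-di-O-benzyl-6-iodoapigenin F3. Suzuki–Miyaura coupling of F3 with F1 (Pd(OAc)2, SPhos, K3PO4, toluene, 90 °C) should give the 6-aryl-7,4'-di-O-benzyl flavone F4, and hydrogenolysis of both benzyl ethers (H2, Pd/C, THF/MeOH) gives 23.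

2. Step 9. The peroxide anion or the ynolate may attack the methyl ester, oxygen transfer may stay incomplete, or the siloxyalkyne may hydrolyse on silica. The fallback keeps the benzannulation but carries a bromine in place of the ester until ring A exists; it sets out from diazoketone 9 and alkyne 11 and comes back at 21. Commercial 4-bromo-2-iodoanisole (COc1ccc(Br)cc1I) is coupled with 11 at the iodide only (PdCl2(PPh3)2, CuI, Et3N, rt) to [(5-bromo-2-methoxyphenyl)ethynyl]trimethylsilane F5. K2CO3/MeOH gives 4-bromo-2-ethynyl-1-methoxybenzene F6. The same oxidation and silylation as in step 9, now with no electrophilic group on the ring, gives {[(5-bromo-2-methoxyphenyl)ethynyl]oxy}triisopropylsilane F7. Benzannulation of F7 with 9 under the conditions of step 10 gives the 6-(5-bromo-2-methoxyphenyl)flavone F8. Methoxycarbonylation of the aryl bromide (Pd(OAc)2, Xantphos, CO 1 atm, MeOH, Et3N, toluene, 80 °C) then installs the ester and delivers 21; should the C7 silyl ether be shed under these conditions, the product is 22, which lies on the route as well.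

3. Step 6. Diazomethane may add as a dipole across the doubly activated C2=C3 bond of the pyranone acyl chloride, or HCl may convert the diazoketone into the chloromethyl ketone. The fallback makes the diazo group by diazo transfer instead; it sets out from acid chloride 8 and comes back at 9. Negishi-type acylation of 8 (MeZnCl, Pd(PPh3)4 cat., THF, 0 °C) should give 2-acetyl-6-[4-(benzyloxy)phenyl]-4H-pyran-4-one F9. Its lithium enolate (LiN(SiMe3)2, THF, −78 °C) is trifluoroacetylated with CF3CO2CH2CF3 to the trifluoromethyl diketone F10, which is not isolated. Detrifluoroacetylative diazo transfer (MsN3, Et3N, H2O, MeCN, rt) then gives 9.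

**Further compounds**

F1 | step 10 | methyl 4-methoxy-3-(4,4,5,5-tetramethyl-1,3,2-dioxaborolan-2-yl)benzoate | COC(=O)c1ccc(OC)c(B2OC(C)(C)C(C)(C)O2)c1
F2 | step 10 | 7-(benzyloxy)-2-[4-(benzyloxy)phenyl]-5-hydroxy-4H-chromen-4-one | O=c1cc(-c2ccc(OCc3ccccc3)cc2)oc2cc(OCc3ccccc3)cc(O)c12
F3 | step 10 | 7-(benzyloxy)-2-[4-(benzyloxy)phenyl]-5-hydroxy-6-iodo-4H-chromen-4-one | O=c1cc(-c2ccc(OCc3ccccc3)cc2)oc2cc(OCc3ccccc3)c(I)c(O)c12
F4 | step 10 | methyl 3-{7-(benzyloxy)-2-[4-(benzyloxy)phenyl]-5-hydroxy-4-oxo-4H-chromen-6-yl}-4-methoxybenzoate | COC(=O)c1ccc(OC)c(-c2c(OCc3ccccc3)cc3oc(-c4ccc(OCc5ccccc5)cc4)cc(=O)c3c2O)c1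
F5 | step 9 | [(5-bromo-2-methoxyphenyl)ethynyl]trimethylsilane | COc1ccc(Br)cc1C#C[Si](C)(C)C
F6 | step 9 | 4-bromo-2-ethynyl-1-methoxybenzene | COc1ccc(Br)cc1C#C
F7 | step 9 | {[(5-bromo-2-methoxyphenyl)ethynyl]oxy}triisopropylsilane | COc1ccc(Br)cc1C#CO[Si](C(C)C)(C(C)C)C(C)C
F8 | step 9 | 2-[4-(benzyloxy)phenyl]-6-(5-bromo-2-methoxyphenyl)-5-hydroxy-7-[(triisopropylsilyl)oxy]-4H-chromen-4-one | COc1ccc(Br)cc1-c1c(O[Si](C(C)C)(C(C)C)C(C)C)cc2oc(-c3ccc(OCc4ccccc4)cc3)cc(=O)c2c1O
F9 | step 6 | 2-acetyl-6-[4-(benzyloxy)phenyl]-4H-pyran-4-one | CC(=O)c1cc(=O)cc(-c2ccc(OCc3ccccc3)cc2)o1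
F10 | step 6 | 1-{6-[4-(benzyloxy)phenyl]-4-oxo-4H-pyran-2-yl}-4,4,4-trifluorobutane-1,3-dione | O=C(CC(=O)C(F)(F)F)c1cc(=O)cc(-c2ccc(OCc3ccccc3)cc2)o1
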